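Ring B of the target bears oxygen on four neighbouring carbons, C6–C9. The bond between the two β-carbinol carbons C7 and C8 lies beside the α-oriented ether oxygen at C9 of ring C, and this C7–C8 bond is the disconnection. A sclareolide-derived 9α,13-epoxylabd-7-ene is cut open at C7=C8 to a seco keto aldehyde. In it, ring A carries a CH(OTBS)CHO arm at C5, and C10 carries the finished tetrahydrofuran ring C with its acetyl group and both protected C13 arms. SmI2 then rejoins aldehyde and ketone, closing ring B and setting C7 and C8 as the cis-7β,8β-diol in one operation. Five functional-group steps complete the dihydrofuran.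

Key step: step 18

Remark: labdane numbering is used and α denotes the face opposite the C10 methyl; the acetal-type carbons formed in the ozonide (C7, C8) and in ring D before the last step (C15) are mixtures that converge and are drawn without configuration.
Abbreviations: TBS = tert-butyldimethylsilyl, TBDPS = tert-butyldiphenylsilyl.

Step 1
Reactants: 1 (+)-sclareolide
Product: 2 methyl 13,14,15,16-tetranorlabd-8(9)-en-12-oate
Conditions: conc. H2SO4, MeOH, reflux
Reagents that add atoms: methanol, CO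
Why: Acid-catalysed lactone methanolysis and E1 dehydration of the C8 tertiary alcohol under equilibrating conditions should settle on the tetrasubstituted, most stable C8=C9 alkene, while C5 and C10 are untouched.

Step 2
Reactants: 2 methyl 13,14,15,16-tetranorlabd-8(9)-en-12-oate
Product: 3 13,14,15,16-tetranorlabd-8(9)-en-12-ol
Conditions: LiAlH4, Et2O, 0 °C
Reagents that add atoms: none
Why: Hydride reduction of an ester to the primary alcohol leaves the isolated alkene inert.

Step 3
Reactants: 3 13,14,15,16-tetranorlabd-8(9)-en-12-ol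
Product: 4 12-bromo-13,14,15,16-tetranorlabd-8(9)-ene
Conditions: CBr4, PPh3, CH2Cl2, 0 °C
Reagents that add atoms: carbon tetrabromide, BrC(Br)(Br)Br
Why: The Appel reaction converts the primary alcohol into the bromide under neutral conditions that do not isomerise the alkene.

Step 4
Reactants: 5 propargyl alcohol
Product: 6 tert-butyl(diphenyl)(prop-2-yn-1-yloxy)silane
Conditions: TBDPSCl, imidazole, CH2Cl2, rt
Reagents that add atoms: tert-butyl(chloro)diphenylsilane, CC(C)(C)[Si](Cl)(c1ccccc1)c1ccccc1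
Why: Standard imidazole-promoted silylation of a primary alcohol installs the O16 protecting group, chosen to outlast chromium, base, acid and ozone.

Step 5
Reactants: 6 tert-butyl(diphenyl)(prop-2-yn-1-yloxy)silane
Product: 8 ethyl 4-(TBDPS-oxy)but-2-ynoate, via lithium acetylide 7 (not isolated)
Conditions: n-BuLi, THF, −78 °C; ClCO2Et, −78 °C to 0 °C
Reagents that add atoms: ethyl chloroformate, CCOC(=O)Cl
Why: Deprotonation of the terminal alkyne and C-acylation with a chloroformate give the ynoate that holds C13–C16.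

Step 6
Reactants: 4 12-bromo-13,14,15,16-tetranorlabd-8(9)-ene; 8 ethyl 4-(TBDPS-oxy)but-2-ynoate
Product: 12 ethyl (13Z)-16-(TBDPS-oxy)labda-8(9),13-dien-15-oate, via Grignard reagent 9 (not isolated), via alkylcopper 10 (not isolated), via alkenylcopper adduct 11 (not isolated)
Conditions: 4, Mg, THF, 40 °C; CuBr·SMe2, THF–Me2S, −40 °C; 8, −78 °C; aq NH4Cl, −78 °C
Reagents that add atoms: none
Why: In this syn-carbocupration of an ynoate, carbon and copper add to the same side and cold protonation keeps the geometry, so C12 ends trans to the ester and the C12–C13 bond forms with a defined 13Z alkene.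

Step 7
Reactants: 12 ethyl (13Z)-16-(TBDPS-oxy)labda-8(9),13-dien-15-oate
Product: 13 (13Z)-16-(TBDPS-oxy)labda-8(9),13-dien-15-ol
Conditions: i-Bu2AlH, CH2Cl2, −78 °C
Reagents that add atoms: none
Why: 1,2-Reduction of the enoate with a dialkylaluminium hydride gives the allylic alcohol without touching alkene geometry or the silyl ether.

Step 8
Reactants: 13 (13Z)-16-(TBDPS-oxy)labda-8(9),13-dien-15-ol
Product: 14 (13R,14S)-13,14-epoxy-16-(TBDPS-oxy)labd-8(9)-en-15-ol
Conditions: Ti(OiPr)4 (cat.), L-(+)-diethyl tartrate (cat.), t-BuOOH, 4 Å MS, CH2Cl2, −20 °C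
Reagents that add atoms: tert-butyl hydroperoxide, CC(C)(C)OO
Why: In this Sharpless asymmetric epoxidation, reagent control of the kind that turns nerol into its (2S,3R)-epoxy alcohol with L-(+)-tartrate sets C13 (R) and C14 (S); the C8=C9 alkene lacks a directing hydroxyl and stays, and the minor epoxide is a separable diastereomer.

Step 9
Reactants: 14 (13R,14S)-13,14-epoxy-16-(TBDPS-oxy)labd-8(9)-en-15-ol
Product: 15 (13S)-16-(TBDPS-oxy)labd-8(9)-ene-13,15-diol
Conditions: NaAlH2(OCH2CH2OMe)2, THF, 0 °C to rt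
Reagents that add atoms: none
Why: In this regioselective reductive opening of a 2,3-epoxy alcohol to the 1,3-diol, the O15-bound aluminate delivers hydride to C14 and the C13–O bond is kept, so the tertiary carbinol keeps its spatial arrangement (13S only through changed priorities).

Step 10
Reactants: 15 (13S)-16-(TBDPS-oxy)labd-8(9)-ene-13,15-diol
Product: 16 (13S)-13-hydroxy-16-(TBDPS-oxy)labd-8(9)-en-15-al
Conditions: TEMPO (cat.), PhI(OAc)2, CH2Cl2, rt
Reagents that add atoms: none
Why: Oxoammonium-catalysed oxidation takes only the primary alcohol and stops at the aldehyde, and the tertiary alcohol cannot react.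

Step 11
Reactants: 16 (13S)-13-hydroxy-16-(TBDPS-oxy)labd-8(9)-en-15-al
Product: 17 (13S)-15,15-dimethoxy-16-(TBDPS-oxy)labd-8(9)-en-13-ol
Conditions: HC(OMe)3, PPTS (cat.), MeOH, rt
Reagents that add atoms: trimethyl orthoformate, COC(OC)OC; methanol, CO
Why: Acid-catalysed acetalisation with orthoformate as water scavenger is mild enough to avoid dehydration of the β-hydroxy aldehyde.

Step 12
Reactants: 17 (13S)-15,15-dimethoxy-16-(TBDPS-oxy)labd-8(9)-en-13-ol
Product: 18 (13S)-13-hydroxy-15,15-dimethoxy-16-(TBDPS-oxy)labd-8(9)-en-7-one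
Conditions: CrO3, 3,5-dimethylpyrazole, CH2Cl2, −20 °C
Reagents that add atoms: chromium trioxide, O=[Cr](=O)=O
Why: In this allylic oxidation with the CrO3–dimethylpyrazole complex, the ring methylene C7 is the most accessible of the three allylic positions (C11 is shielded by the C10 methyl and the side chain, C17 is only a methyl), so the 8-en-7-one should result.

Step 13
Reactants: 18 (13S)-13-hydroxy-15,15-dimethoxy-16-(TBDPS-oxy)labd-8(9)-en-7-one
Product: 20 (13S)-6α,13-dihydroxy-15,15-dimethoxy-16-(TBDPS-oxy)labd-8(9)-en-7-one, via dipotassium dienolate 19 (not isolated)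
Conditions: KN(SiMe3)2 (2.2 equiv), THF, −78 °C; 2-(phenylsulfonyl)-3-phenyloxaziridine, −78 °C; aq NH4Cl
Reagents that add atoms: 2-(phenylsulfonyl)-3-phenyloxaziridine, O=S(=O)(c1ccccc1)N1OC1c1ccccc1
Why: Kinetic α′-deprotonation at C6 (one equivalent of base is spent on the 13-OH) is followed by N-sulfonyloxaziridine enolate hydroxylation; the axial methyls on C4 and C10 cover the β face of C6, so oxygen arrives from the α face and gives the equatorial 6α-alcohol while ring B is still intact.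

Step 14
Reactants: 20 (13S)-6α,13-dihydroxy-15,15-dimethoxy-16-(TBDPS-oxy)labd-8(9)-en-7-one
Product: 21 (13S)-6α-(TBS-oxy)-13-hydroxy-15,15-dimethoxy-16-(TBDPS-oxy)labd-8(9)-en-7-one
Conditions: TBSOTf (1.05 equiv), 2,6-lutidine, CH2Cl2, −78 °C
Reagents that add atoms: tert-butyldimethylsilyl triflate, CC(C)(C)[Si](C)(C)OS(=O)(=O)C(F)(F)F
Why: Silyl triflate silylation at low temperature picks the secondary 6α-OH over the crowded tertiary 13-OH, and silyl ethers on O6 and O16 tolerate ozone (a benzylic ether would not) and can leave together in step 20.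

Step 15
Reactants: 21 (13S)-6α-(TBS-oxy)-13-hydroxy-15,15-dimethoxy-16-(TBDPS-oxy)labd-8(9)-en-7-one
Product: 22 (13S)-6α-(TBS-oxy)-15,15-dimethoxy-16-(TBDPS-oxy)labd-8(9)-ene-7β,13-diol
Conditions: NaBH4, CeCl3·7H2O, MeOH, −78 °C to −20 °C
Reagents that add atoms: none
Why: In this Luche 1,2-reduction, axial hydride delivery from the α face should give the 7β-alcohol, a centre that is erased again in step 16.

Step 16
Reactants: 22 (13S)-6α-(TBS-oxy)-15,15-dimethoxy-16-(TBDPS-oxy)labd-8(9)-ene-7β,13-diol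
Product: 23 (13S)-9α,13-epoxy-6α-(TBS-oxy)-15,15-dimethoxy-16-(TBDPS-oxy)labd-7-ene
Conditions: camphorsulfonic acid (cat.), 4 Å MS, CH2Cl2, 0 °C
Reagents that add atoms: none
Why: This is an acid-catalysed cyclodehydration through an allyl cation, the reaction type used for theaspirane-like 1-oxaspiro[4.5]dec-6-enes: loss of the C7 hydroxyl gives the C7–C8–C9 cation and the 13-OH captures its tertiary end in a 5-exo closure along the axial α trajectory, away from the C10 methyl, so O is 9α and C11 stays equatorial, while the C13–O bond is never broken.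

Step 17
Reactants: 23 (13S)-9α,13-epoxy-6α-(TBS-oxy)-15,15-dimethoxy-16-(TBDPS-oxy)labd-7-ene
Product: 25 (13S)-9α,13-epoxy-6α-(TBS-oxy)-15,15-dimethoxy-8-oxo-16-(TBDPS-oxy)-7,8-secolabdan-7-al, via secondary ozonide 24 (not isolated)
Conditions: O3, CH2Cl2, −78 °C (Sudan Red 7B end point); PPh3, −78 °C to rt
Reagents that add atoms: ozone, [O-][O+]=O
Why: Ozonolysis with reductive work-up cleaves the only C=C bond to the C7 aldehyde and the C8 methyl ketone without touching C6 or C9, and the dye end point keeps excess ozone away from the acetal C–H.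

Step 18
Reactants: 25 (13S)-9α,13-epoxy-6α-(TBS-oxy)-15,15-dimethoxy-8-oxo-16-(TBDPS-oxy)-7,8-secolabdan-7-al
Product: 27 (13S)-9α,13-epoxy-6α-(TBS-oxy)-15,15-dimethoxy-16-(TBDPS-oxy)labdane-7β,8β-diol, via samarium diolate 26 (not isolated)
Conditions: SmI2 (3 equiv, 0.1 M in THF), slow addition of 25 in THF (high dilution), −78 °C to −20 °C; pH 7 buffer
Reagents that add atoms: none
Why: Divalent samarium gives one electron to the more easily reduced C7 aldehyde, the metal-bound ketyl adds to the C8 ketone held on the same samarium, and a second electron plus aqueous work-up deliver the diol, which is the intramolecular ketyl–carbonyl pinacol coupling of a 1,6-keto aldehyde known to give cis-cyclohexane-1,2-diols. Ring B closes in a 6-exo-trig radical mode through a chair in which the C6 silyloxy group and the C8 methyl are equatorial. At C8 the methyl avoids the 1,3-diaxial clash with the C10 methyl, so O8 becomes axial β, antiperiplanar to the axial C9–O bond, which also lowers dipole repulsion. At C7 the samarium bridge forces O7 gauche to O8, that is equatorial β and trans to the 6α-silyloxy group. The step needs coupling to win over α-C–O cleavage at C6 or C9, over plain carbonyl reduction and over dimerisation; leaving out HMPA and proton donors, low temperature and slow addition under dilution serve this, and a cold quench limits silyl migration from O6 to O7.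

Step 19
Reactants: 27 (13S)-9α,13-epoxy-6α-(TBS-oxy)-15,15-dimethoxy-16-(TBDPS-oxy)labdane-7β,8β-diol
Product: 28 (13S)-7β-acetoxy-9α,13-epoxy-6α-(TBS-oxy)-15,15-dimethoxy-16-(TBDPS-oxy)labdan-8β-ol
Conditions: Ac2O, DMAP (cat.), pyridine, rt
Reagents that add atoms: acetic anhydride, CC(=O)OC(C)=O
Why: In this DMAP-catalysed acylation only the secondary equatorial 7β-OH reacts, since the tertiary axial 8β-OH is too hindered.

Step 20
Reactants: 28 (13S)-7β-acetoxy-9α,13-epoxy-6α-(TBS-oxy)-15,15-dimethoxy-16-(TBDPS-oxy)labdan-8β-ol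
Product: 30 (13S)-7β-acetoxy-9α,13:15,16-diepoxy-15-methoxylabdane-6α,8β-diol, via 6α,8β,16-triol 29 (not isolated)
Conditions: HF·pyridine, pyridine, THF, 0 °C to rt; crude 29, PPTS (cat.), CH2Cl2, rt
Reagents that add atoms: none
Why: Fluoride desilylation of both silyl ethers in a non-basic medium (no acetyl migration) is followed by acid-catalysed transacetalisation, in which the freed 16-OH displaces one methoxy group in a 5-exo closure of ring D; the new C15 centre is an anomeric mixture of no consequence.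

Step 21
Reactants: 30 (13S)-7β-acetoxy-9α,13:15,16-diepoxy-15-methoxylabdane-6α,8β-diol
Product: 31 (13S)-7β-acetoxy-9α,13:15,16-diepoxy-8β-hydroxy-15-methoxylabdan-6-one
Conditions: Dess–Martin periodinane, NaHCO3, CH2Cl2, rt
Reagents that add atoms: none
Why: Dess–Martin oxidation takes the only secondary alcohol, since O16 is locked in the acetal and the 8β-OH is tertiary; the trans ring fusion at C5 and the equatorial 7β-acetate are the stable arrangements next to the new ketone.

Step 22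
Reactants: 31 (13S)-7β-acetoxy-9α,13:15,16-diepoxy-8β-hydroxy-15-methoxylabdan-6-one
Product: 32 (13S)-7β-acetoxy-9α,13:15,16-diepoxy-8β,15-dihydroxylabdan-6-one
Conditions: PPTS (cat.), acetone–H2O, rt
Reagents that add atoms: water, O
Why: A 2-methoxytetrahydrofuran acetal hydrolyses under very mild acid, and in a water-rich medium the oxocarbenium ion is captured faster than it can lose a proton, so the lactol should form without opening ring C.

Step 23
Reactants: 32 (13S)-7β-acetoxy-9α,13:15,16-diepoxy-8β,15-dihydroxylabdan-6-one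
Product: 34 (13S)-7β-acetoxy-9α,13:15,16-diepoxy-8β-hydroxylabd-14-en-6-one (CNP0284584.1), via anomeric mesylate 33 (not isolated)
Conditions: MsCl, Et3N, CH2Cl2, −20 °C to rt
Reagents that add atoms: none
Why: In this lactol dehydration through the anomeric mesylate, C13 is quaternary, so elimination by Et3N can only place the double bond between C14 and C15; the basic medium protects the acid-labile enol ether, and the hindered tertiary 8β-OH should not be sulfonylated.

Compound list
1 | (+)-sclareolide | C1C[C@H]2C(C)(C)CCC[C@]2(C)[C@H]3CC(=O)O[C@]13C | starting material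
2 | methyl 13,14,15,16-tetranorlabd-8(9)-en-12-oate | COC(=O)CC1=C(C)CC[C@H]2C(C)(C)CCC[C@]12C | intermediate
3 | 13,14,15,16-tetranorlabd-8(9)-en-12-ol | OCCC1=C(C)CC[C@H]2C(C)(C)CCC[C@]12C | intermediate
4 | 12-bromo-13,14,15,16-tetranorlabd-8(9)-ene | BrCCC1=C(C)CC[C@H]2C(C)(C)CCC[C@]12C | intermediate
5 | propargyl alcohol | C#CCO | starting material
6 | tert-butyl(diphenyl)(prop-2-yn-1-yloxy)silane | C#CCO[Si](c1ccccc1)(c1ccccc1)C(C)(C)C | intermediate
7 | lithium acetylide of 6 | [Li]C#CCO[Si](c1ccccc1)(c1ccccc1)C(C)(C)C | intermediate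
8 | ethyl 4-(TBDPS-oxy)but-2-ynoate | CCOC(=O)C#CCO[Si](c1ccccc1)(c1ccccc1)C(C)(C)C | intermediate
9 | Grignard reagent of 4 (C12–MgBr) | Br[Mg]CCC1=C(C)CC[C@H]2C(C)(C)CCC[C@]12C | intermediate
10 | alkylcopper (C12–Cu) | [Cu]CCC1=C(C)CC[C@H]2C(C)(C)CCC[C@]12C | intermediate
11 | alkenylcopper adduct (Cu on C14, cis to C12) | CCOC(=O)/C([Cu])=C(/CCC1=C(C)CC[C@H]2C(C)(C)CCC[C@]12C)CO[Si](c1ccccc1)(c1ccccc1)C(C)(C)C | intermediate
12 | ethyl (13Z)-16-(TBDPS-oxy)labda-8(9),13-dien-15-oate | CCOC(=O)/C=C(/CCC1=C(C)CC[C@H]2C(C)(C)CCC[C@]12C)CO[Si](c1ccccc1)(c1ccccc1)C(C)(C)C | intermediate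
13 | (13Z)-16-(TBDPS-oxy)labda-8(9),13-dien-15-ol | OC/C=C(/CCC1=C(C)CC[C@H]2C(C)(C)CCC[C@]12C)CO[Si](c1ccccc1)(c1ccccc1)C(C)(C)C | intermediate
14 | (13R,14S)-13,14-epoxy-16-(TBDPS-oxy)labd-8(9)-en-15-ol | OC[C@@H]1O[C@]1(CCC2=C(C)CC[C@H]3C(C)(C)CCC[C@]23C)CO[Si](c1ccccc1)(c1ccccc1)C(C)(C)C | intermediate
15 | (13S)-16-(TBDPS-oxy)labd-8(9)-ene-13,15-diol | OCC[C@@](O)(CCC1=C(C)CC[C@H]2C(C)(C)CCC[C@]12C)CO[Si](c1ccccc1)(c1ccccc1)C(C)(C)C | intermediate
16 | (13S)-13-hydroxy-16-(TBDPS-oxy)labd-8(9)-en-15-al | O=CC[C@@](O)(CCC1=C(C)CC[C@H]2C(C)(C)CCC[C@]12C)CO[Si](c1ccccc1)(c1ccccc1)C(C)(C)C | intermediate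
17 | (13S)-15,15-dimethoxy-16-(TBDPS-oxy)labd-8(9)-en-13-ol | COC(OC)C[C@@](O)(CCC1=C(C)CC[C@H]2C(C)(C)CCC[C@]12C)CO[Si](c1ccccc1)(c1ccccc1)C(C)(C)C | intermediate
18 | (13S)-13-hydroxy-15,15-dimethoxy-16-(TBDPS-oxy)labd-8(9)-en-7-one | COC(OC)C[C@@](O)(CCC1=C(C)C(=O)C[C@H]2C(C)(C)CCC[C@]12C)CO[Si](c1ccccc1)(c1ccccc1)C(C)(C)C | intermediate
19 | dipotassium 13-alkoxide 6,8-dien-7-olate of 18 | [K+].[K+].COC(OC)C[C@@]([O-])(CCC1=C(C)C([O-])=C[C@H]2C(C)(C)CCC[C@]12C)CO[Si](c1ccccc1)(c1ccccc1)C(C)(C)C | intermediate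
20 | (13S)-6α,13-dihydroxy-15,15-dimethoxy-16-(TBDPS-oxy)labd-8(9)-en-7-one | COC(OC)C[C@@](O)(CCC1=C(C)C(=O)[C@H](O)[C@H]2C(C)(C)CCC[C@]12C)CO[Si](c1ccccc1)(c1ccccc1)C(C)(C)C | intermediate
21 | (13S)-6α-(TBS-oxy)-13-hydroxy-15,15-dimethoxy-16-(TBDPS-oxy)labd-8(9)-en-7-one | COC(OC)C[C@@](O)(CCC1=C(C)C(=O)[C@H](O[Si](C)(C)C(C)(C)C)[C@H]2C(C)(C)CCC[C@]12C)CO[Si](c1ccccc1)(c1ccccc1)C(C)(C)C | intermediate
22 | (13S)-6α-(TBS-oxy)-15,15-dimethoxy-16-(TBDPS-oxy)labd-8(9)-ene-7β,13-diol | COC(OC)C[C@@](O)(CCC1=C(C)[C@@H](O)[C@H](O[Si](C)(C)C(C)(C)C)[C@H]2C(C)(C)CCC[C@]12C)CO[Si](c1ccccc1)(c1ccccc1)C(C)(C)C | intermediate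
23 | (13S)-9α,13-epoxy-6α-(TBS-oxy)-15,15-dimethoxy-16-(TBDPS-oxy)labd-7-ene | CC1=C[C@H](O[Si](C)(C)C(C)(C)C)[C@H]2C(C)(C)CCC[C@]2(C)[C@@]13CC[C@@](CO[Si](c4ccccc4)(c4ccccc4)C(C)(C)C)(CC(OC)OC)O3 | intermediate
24 | secondary ozonide of 23 (1,2,4-trioxolane across C7 and C8) | CC12OOC(O1)[C@H](O[Si](C)(C)C(C)(C)C)[C@H]3C(C)(C)CCC[C@]3(C)[C@@]24CC[C@@](CO[Si](c5ccccc5)(c5ccccc5)C(C)(C)C)(CC(OC)OC)O4 | intermediate
25 | (13S)-9α,13-epoxy-6α-(TBS-oxy)-15,15-dimethoxy-8-oxo-16-(TBDPS-oxy)-7,8-secolabdan-7-al | O=C[C@H](O[Si](C)(C)C(C)(C)C)[C@H]1C(C)(C)CCC[C@]1(C)[C@@]2(CC[C@@](CO[Si](c3ccccc3)(c3ccccc3)C(C)(C)C)(CC(OC)OC)O2)C(C)=O | intermediate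
26 | bis(diiodosamarium) 7β,8β-diolate of 27 | I[Sm](I)O[C@H]1[C@H](O[Si](C)(C)C(C)(C)C)[C@H]2C(C)(C)CCC[C@]2(C)[C@@]3(CC[C@@](CO[Si](c4ccccc4)(c4ccccc4)C(C)(C)C)(CC(OC)OC)O3)[C@@]1(C)O[Sm](I)I | intermediate
27 | (13S)-9α,13-epoxy-6α-(TBS-oxy)-15,15-dimethoxy-16-(TBDPS-oxy)labdane-7β,8β-diol | O[C@H]1[C@H](O[Si](C)(C)C(C)(C)C)[C@H]2C(C)(C)CCC[C@]2(C)[C@@]3(CC[C@@](CO[Si](c4ccccc4)(c4ccccc4)C(C)(C)C)(CC(OC)OC)O3)[C@@]1(C)O | intermediate
28 | (13S)-7β-acetoxy-9α,13-epoxy-6α-(TBS-oxy)-15,15-dimethoxy-16-(TBDPS-oxy)labdan-8β-ol | CC(=O)O[C@H]1[C@H](O[Si](C)(C)C(C)(C)C)[C@H]2C(C)(C)CCC[C@]2(C)[C@@]3(CC[C@@](CO[Si](c4ccccc4)(c4ccccc4)C(C)(C)C)(CC(OC)OC)O3)[C@@]1(C)O | intermediate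
29 | (13S)-7β-acetoxy-9α,13-epoxy-15,15-dimethoxylabdane-6α,8β,16-triol | CC(=O)O[C@H]1[C@H](O)[C@H]2C(C)(C)CCC[C@]2(C)[C@@]3(CC[C@@](CO)(CC(OC)OC)O3)[C@@]1(C)O | intermediate
30 | (13S)-7β-acetoxy-9α,13:15,16-diepoxy-15-methoxylabdane-6α,8β-diol | CC(=O)O[C@H]1[C@H](O)[C@H]2C(C)(C)CCC[C@]2(C)[C@@]3(CC[C@@]4(CC(OC)OC4)O3)[C@@]1(C)O | intermediate
31 | (13S)-7β-acetoxy-9α,13:15,16-diepoxy-8β-hydroxy-15-methoxylabdan-6-one | CC(=O)O[C@H]1C(=O)[C@H]2C(C)(C)CCC[C@]2(C)[C@@]3(CC[C@@]4(CC(OC)OC4)O3)[C@@]1(C)O | intermediate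
32 | (13S)-7β-acetoxy-9α,13:15,16-diepoxy-8β,15-dihydroxylabdan-6-one | CC(=O)O[C@H]1C(=O)[C@H]2C(C)(C)CCC[C@]2(C)[C@@]3(CC[C@@]4(CC(O)OC4)O3)[C@@]1(C)O | intermediate
33 | 15-O-mesylate of 32 | CC(=O)O[C@H]1C(=O)[C@H]2C(C)(C)CCC[C@]2(C)[C@@]3(CC[C@@]4(CC(OS(C)(=O)=O)OC4)O3)[C@@]1(C)O | intermediate
34 | (13S)-7β-acetoxy-9α,13:15,16-diepoxy-8β-hydroxylabd-14-en-6-one (CNP0284584.1) | CC(=O)O[C@H]1C(=O)[C@H]2C(C)(C)CCC[C@]2(C)[C@@]2(CC[C@@]3(C=COC3)O2)[C@@]1(C)O | target

Total step count: 23.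
Longest linear sequence: 21 steps, from 1 through steps 1–3 and 6–23 to 34.

Steps most likely to fail

Step 18. The ketyl may take up a second electron before it closes the ring. That would lead to plain reduction of the aldehyde or to loss of the α-oxygen substituent at C6 or C9. The chelate may also fail to control both faces.
- The fallback sets out from 25 and makes the same C7–C8 bond by polarity reversal instead of electron transfer.
- An N-heterocyclic carbene, generated from a bicyclic triazolium tetrafluoroborate with Et3N in THF, adds to the aldehyde. The resulting acyl-anion equivalent attacks the C8 ketone in an intramolecular crossed benzoin reaction.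
- This should give (13S)-9α,13-epoxy-6α-(TBS-oxy)-8β-hydroxy-15,15-dimethoxy-16-(TBDPS-oxy)labdan-7-one F1, with the C8 methyl equatorial for the same steric reason as in the main route.
- NaBH4 in MeOH at −20 °C should then deliver hydride axially from the α face and give the equatorial 7β-alcohol, which rejoins the route at 27.

Step 16. The allyl cation may lose a proton to give dienes, the product may re-ionise at its tertiary allylic ether, or acid may erode the acetal and the silyl ethers before the hindered tertiary hydroxyl closes the ring.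
- The fallback sets out from 22 and forms the C9–O bond by epoxide opening instead of cation capture.
- Hydroxyl-directed epoxidation with VO(acac)2 (cat.) and t-BuOOH in CH2Cl2 should place oxygen syn to the 7β-OH. This should give (13S)-8β,9β-epoxy-6α-(TBS-oxy)-15,15-dimethoxy-16-(TBDPS-oxy)labdane-7β,13-diol F2.
- Catalytic camphorsulfonic acid then lets the 13-OH open the epoxide at C9 from the α face (5-exo-tet, inversion, trans-diaxial). This rejoins the route at 27 and skips steps 16–18.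
- The detour depends on epoxidation of the face that carries the C10 methyl, which is why it is held in reserve.

Step 23. The anomeric mesylate may ionise, and the enol ether, once formed, may push out the C13 ether oxygen, so that ring C opens and ring D aromatises.
- The fallback sets out from 31, avoids the lactol and ends with a thermal syn-elimination in a neutral medium.
- PhSH with PPTS (cat.) in CH2Cl2 exchanges the methoxy group and should give (13S)-7β-acetoxy-9α,13:15,16-diepoxy-8β-hydroxy-15-(phenylthio)labdan-6-one F3.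
- One equivalent of mCPBA at −78 °C should give the sulfoxide (13S)-7β-acetoxy-9α,13:15,16-diepoxy-8β-hydroxy-15-(phenylsulfinyl)labdan-6-one F4.
- Heating F4 in toluene over solid NaHCO3 eliminates toward C14, the only β-hydrogen-bearing carbon, and rejoins the route at 34.

Further compounds
F1 | step 18 | (13S)-9α,13-epoxy-6α-(TBS-oxy)-8β-hydroxy-15,15-dimethoxy-16-(TBDPS-oxy)labdan-7-one | O=C1[C@H](O[Si](C)(C)C(C)(C)C)[C@H]2C(C)(C)CCC[C@]2(C)[C@@]3(CC[C@@](CO[Si](c4ccccc4)(c4ccccc4)C(C)(C)C)(CC(OC)OC)O3)[C@@]1(C)O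
F2 | step 16 | (13S)-8β,9β-epoxy-6α-(TBS-oxy)-15,15-dimethoxy-16-(TBDPS-oxy)labdane-7β,13-diol | COC(OC)C[C@@](O)(CC[C@]12O[C@@]1(C)[C@@H](O)[C@H](O[Si](C)(C)C(C)(C)C)[C@H]3C(C)(C)CCC[C@]23C)CO[Si](c1ccccc1)(c1ccccc1)C(C)(C)C
F3 | step 23 | (13S)-7β-acetoxy-9α,13:15,16-diepoxy-8β-hydroxy-15-(phenylthio)labdan-6-one | CC(=O)O[C@H]1C(=O)[C@H]2C(C)(C)CCC[C@]2(C)[C@@]3(CC[C@@]4(CC(Sc5ccccc5)OC4)O3)[C@@]1(C)O
F4 | step 23 | (13S)-7β-acetoxy-9α,13:15,16-diepoxy-8β-hydroxy-15-(phenylsulfinyl)labdan-6-one | CC(=O)O[C@H]1C(=O)[C@H]2C(C)(C)CCC[C@]2(C)[C@@]3(CC[C@@]4(CC(S(=O)c5ccccc5)OC4)O3)[C@@]1(C)O
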